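**Plan**
- The target is a depside with no stereocentre. The first cut is the aryl ester C(=O)–O bond between the ring A carbonyl and O-4' of ring B, together with the 2'-O–CH3 bond. Both rings then lead back to one arene, methyl 2,4-dihydroxy-6-propylbenzoate.
- That arene is cut at C3'–C4' and C1'–C6'. C1'(CO2Me)–C2'(O)–C3' is an acetoacetate unit and C4'(O)–C5'–C6'(propyl) is a 3-oxohexanoyl unit.
- The enabling feature is the pattern of ring B (ester carbon on C1', oxygens on C2' and C4', propyl on C6'), which recurs in ring A. It maps onto a 1,3-bis(silyloxy)diene plus a β-silyloxy enoyl chloride, and the ring formed carries one ester-chelated hydroxyl (C2') and one free hydroxyl (C4') that can be addressed separately.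
- Forward: the benzene ring is made once by the (3+3) cycloaromatization. One part is dibenzylated and saponified to the ring A acid, which acylates the free 4'-OH of the other part. Methylation of the chelated 2'-OH and hydrogenolysis finish the route.
- The only stereochemical elements on the way are enol ether geometries, which vanish in the arene.

Key step: step 6

Remark: the silyl enol ethers of the route are drawn as Z isomers for definiteness; E/Z mixtures would serve equally, because these double bonds end up in the aromatic ring. The two transient species of the key step are written as neutral silyl compounds although they are presumably titanium-bound in the flask.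

**Step 1**
Reactants: 1 methyl acetoacetate
Product: 2 methyl (Z)-3-(trimethylsilyloxy)but-2-enoate
Conditions: TMSCl, Et3N, hexane, rt; filtration, distillation
Reagents that add atoms: chlorotrimethylsilane, C[Si](C)(C)Cl
Why: O-silylation of the enol of a β-keto ester (silyl enol ether formation) is routine, and precipitation of the amine hydrochloride from hexane should drive it to completion.

**Step 2**
Reactants: 2 methyl (Z)-3-(trimethylsilyloxy)but-2-enoate
Product: 3 (1Z)-1-methoxy-1,3-bis(trimethylsilyloxy)buta-1,3-diene
Conditions: LiN(i-Pr)2, THF, −78 °C; TMSCl, −78 °C → rt; pentane, filtration, concentration (no aqueous work-up)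
Reagents that add atoms: chlorotrimethylsilane, C[Si](C)(C)Cl
Why: Kinetic γ-deprotonation of the β-silyloxy enoate gives a dienolate that TMSCl traps on oxygen, the standard enolate O-silylation route to 1,3-bis(silyloxy)dienes.

**Step 3**
Reactants: 4 methyl 3-oxohexanoate
Product: 5 3-oxohexanoic acid
Conditions: NaOH (1 M aq.), 0 °C → rt; then HCl (2 M aq.) to pH 2 at 0 °C, Et2O extraction, evaporation below 20 °C, used at once
Reagents that add atoms: sodium hydroxide, [Na+].[OH-]
Why: Saponification of an unhindered methyl ester proceeds in dilute base at room temperature, and the β-keto acid should survive cold acidification and isolation because decarboxylation needs the free acid and warmth.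

**Step 4**
Reactants: 5 3-oxohexanoic acid
Product: 6 trimethylsilyl (Z)-3-(trimethylsilyloxy)hex-2-enoate
Conditions: TMSCl (2.2 equiv), Et3N (2.3 equiv), Et2O, 0 °C → rt; filtration, bulb-to-bulb distillation
Reagents that add atoms: chlorotrimethylsilane, C[Si](C)(C)Cl
Why: Double silylation (silyl ester formation plus enol O-silylation) passes through the ammonium carboxylate, which does not decarboxylate, and gives a distillable bis-silyl derivative.

**Step 5**
Reactants: 6 trimethylsilyl (Z)-3-(trimethylsilyloxy)hex-2-enoate
Product: 7 (Z)-3-(trimethylsilyloxy)hex-2-enoyl chloride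
Conditions: (COCl)2 (1.05 equiv), DMF (cat.), CH2Cl2, 0 °C → rt; volatiles removed in vacuo, crude product used directly
Reagents that add atoms: oxalyl chloride, O=C(Cl)C(=O)Cl
Why: Exchange of a silyl ester for an acid chloride with oxalyl chloride under Vilsmeier-type catalysis is neutral, since TMSCl and not HCl is released, so the acid-labile silyl enol ether should persist.

**Step 6**
Reactants: 3 (1Z)-1-methoxy-1,3-bis(trimethylsilyloxy)buta-1,3-diene; 7 (Z)-3-(trimethylsilyloxy)hex-2-enoyl chloride
Product: 10 methyl 2,4-dihydroxy-6-propylbenzoate, via open-chain acylation adduct 8 (not isolated), via cyclised silyloxy diketo ester 9 (not isolated)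
Conditions: TiCl4 (1.1 equiv), CH2Cl2, −78 °C → rt; then H2O/dilute HCl work-up
Reagents that add atoms: none
Why: TiCl4 (a tetravalent titanium Lewis acid) activates acid chloride 7, and the terminal CH2 (C4) of diene 3, its most nucleophilic site, attacks the acyl carbon in a vinylogous Mukaiyama–Claisen acylation that forms C3'–C4' and expels TMSCl, leaving adduct 8 as a silyl enol ether at the future C1'. Titanium coordination of the new ketone then turns the β-silyloxy enone terminus into a vinylogous acyl electrophile, and C1' adds to its β-carbon (the masked ketone carbon, future C6') in a 6-endo-trig Mukaiyama–Michael, aldol-type closure that forms C1'–C6' and gives 9. β-Elimination of trimethylsilanol and enolisation of the two ring carbonyls then deliver the arene, which is the driving force of the cascade. The closest known reaction type is the Chan–Brownbridge (3+3) cycloaromatization of 1,3-bis(silyloxy)dienes with 1,3-dielectrophiles, which counts β-silyloxy enoyl chlorides among its partners. No stereocentre is created. The step needs regioselectivity (diene terminus to the acyl chloride carbon; the reverse pairing would give the 2,6-dihydroxy-4-propyl isomer), and this is secured by the far higher electrophilicity of the acid chloride over the silyl-masked ketone together with the higher nucleophilicity of C4 over C2 of the diene.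

**Step 7**
Reactants: 10 methyl 2,4-dihydroxy-6-propylbenzoate (about half of the batch)
Product: 11 methyl 2,4-bis(benzyloxy)-6-propylbenzoate
Conditions: BnBr (2.5 equiv), K2CO3, DMF, 60 °C
Reagents that add atoms: benzyl bromide, BrCc1ccccc1
Why: Williamson etherification in DMF with excess bromide and carbonate should alkylate both the free 4-OH and the hydrogen-bonded 2-OH while leaving the methyl ester untouched.

**Step 8**
Reactants: 11 methyl 2,4-bis(benzyloxy)-6-propylbenzoate
Product: 12 2,4-bis(benzyloxy)-6-propylbenzoic acid
Conditions: KOH, DMSO/H2O (4:1), 90 °C; then cold dilute HCl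
Reagents that add atoms: potassium hydroxide, [K+].[OH-]
Why: Saponification of a di-ortho-substituted benzoate is achieved with poorly solvated hydroxide in hot aqueous DMSO, conditions to which aryl benzyl ethers are inert.

**Step 9**
Reactants: 12 2,4-bis(benzyloxy)-6-propylbenzoic acid; 10 methyl 2,4-dihydroxy-6-propylbenzoate
Product: 14 methyl 4-{[2,4-bis(benzyloxy)-6-propylbenzoyl]oxy}-2-hydroxy-6-propylbenzoate, via mixed trifluoroacetic anhydride 13 (not isolated)
Conditions: (CF3CO)2O, toluene, rt; aq. NaHCO3 work-up
Reagents that add atoms: none
Why: Esterification through the mixed carboxylic–trifluoroacetic anhydride, the standard depside coupling for electron-rich di-ortho-substituted benzoic acids, should acylate the unhindered 4-OH in preference to the 2-OH, which is hydrogen-bonded to and flanked by the ester.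

**Step 10**
Reactants: 14 methyl 4-{[2,4-bis(benzyloxy)-6-propylbenzoyl]oxy}-2-hydroxy-6-propylbenzoate
Product: 15 methyl 4-{[2,4-bis(benzyloxy)-6-propylbenzoyl]oxy}-2-methoxy-6-propylbenzoate
Conditions: MeI (excess), K2CO3 (anhydrous), acetone, reflux
Reagents that add atoms: iodomethane, CI
Why: Williamson O-methylation of the chelated phenol under anhydrous carbonate conditions should spare the sterically shielded di-ortho-substituted aryl ester and the methyl ester.

**Step 11**
Reactants: 15 methyl 4-{[2,4-bis(benzyloxy)-6-propylbenzoyl]oxy}-2-methoxy-6-propylbenzoate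
Product: 16 methyl 4-[(2,4-dihydroxy-6-propylbenzoyl)oxy]-2-methoxy-6-propylbenzoate
Conditions: H2 (1 atm), 10% Pd/C, EtOAc, rt
Reagents that add atoms: none
Why: Catalytic hydrogenolysis of the two aryl benzyl ethers is neutral and should leave the depside ester, the methyl ester and the aryl methyl ether intact.

**Compound list**
1 | methyl acetoacetate | CC(=O)CC(=O)OC | starting material
2 | methyl (Z)-3-(trimethylsilyloxy)but-2-enoate | C/C(O[Si](C)(C)C)=C/C(=O)OC | intermediate
3 | (1Z)-1-methoxy-1,3-bis(trimethylsilyloxy)buta-1,3-diene | CO/C(O[Si](C)(C)C)=C/C(=C)O[Si](C)(C)C | intermediate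
4 | methyl 3-oxohexanoate | CCCC(=O)CC(=O)OC | starting material
5 | 3-oxohexanoic acid | CCCC(=O)CC(=O)O | intermediate
6 | trimethylsilyl (Z)-3-(trimethylsilyloxy)hex-2-enoate | CCC/C(O[Si](C)(C)C)=C/C(=O)O[Si](C)(C)C | intermediate
7 | (Z)-3-(trimethylsilyloxy)hex-2-enoyl chloride | CCC/C(O[Si](C)(C)C)=C/C(=O)Cl | intermediate
8 | methyl (2Z,6Z)-5-oxo-3,7-bis(trimethylsilyloxy)deca-2,6-dienoate (open-chain acylation adduct, formed in the flask) | COC(=O)/C=C(/CC(=O)/C=C(/CCC)O[Si](C)(C)C)O[Si](C)(C)C | intermediate
9 | methyl 2,4-dioxo-6-propyl-6-(trimethylsilyloxy)cyclohexane-1-carboxylate (formed in the flask; racemic, configuration at C1 and C6 not controlled, both centres lost on aromatization) | CCCC1(O[Si](C)(C)C)CC(=O)CC(=O)C1C(=O)OC | intermediate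
10 | methyl 2,4-dihydroxy-6-propylbenzoate | CCCc1cc(O)cc(O)c1C(=O)OC | intermediate
11 | methyl 2,4-bis(benzyloxy)-6-propylbenzoate | CCCc1cc(OCc2ccccc2)cc(OCc2ccccc2)c1C(=O)OC | intermediate
12 | 2,4-bis(benzyloxy)-6-propylbenzoic acid | CCCc1cc(OCc2ccccc2)cc(OCc2ccccc2)c1C(=O)O | intermediate
13 | 2,4-bis(benzyloxy)-6-propylbenzoic trifluoroacetic anhydride (formed in the flask) | CCCc1cc(OCc2ccccc2)cc(OCc2ccccc2)c1C(=O)OC(=O)C(F)(F)F | intermediate
14 | methyl 4-{[2,4-bis(benzyloxy)-6-propylbenzoyl]oxy}-2-hydroxy-6-propylbenzoate | CCCc1cc(OCc2ccccc2)cc(OCc2ccccc2)c1C(=O)Oc1cc(CCC)c(C(=O)OC)c(O)c1 | intermediate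
15 | methyl 4-{[2,4-bis(benzyloxy)-6-propylbenzoyl]oxy}-2-methoxy-6-propylbenzoate | CCCc1cc(OCc2ccccc2)cc(OCc2ccccc2)c1C(=O)Oc1cc(CCC)c(C(=O)OC)c(OC)c1 | intermediate
16 | methyl 4-[(2,4-dihydroxy-6-propylbenzoyl)oxy]-2-methoxy-6-propylbenzoate | CCCc1cc(O)cc(O)c1C(=O)Oc1cc(CCC)c(C(=O)OC)c(OC)c1 | target

**Step count**
Total: 11 steps. Longest linear sequence: 9 steps (4 → 5 → 6 → 7 → 10 → 11 → 12 → 14 → 15 → 16).

**Steps most likely to fail**

The first is step 6. The acid chloride may lose its enol silyl group and decompose by ketene formation or self-condensation before C-acylation, the diene may be acylated on oxygen, or closure may be slow enough for the open-chain adduct to be hydrolysed on work-up. A fallback that changes the ring construction sets out from methyl acetoacetate 1. Michael addition of its sodium enolate (NaOMe, MeOH, reflux) to methyl (E)-hex-2-enoate, followed in the same pot by Dieckmann closure, should give trans-methyl 2,4-dioxo-6-propylcyclohexane-1-carboxylate F1 (racemic, enolised). Bromine in acetic acid should aromatize it with nuclear bromination to methyl 3,5-dibromo-2,4-dihydroxy-6-propylbenzoate F2. Hydrogenolysis of the two C–Br bonds (H2, Pd/C, NaOAc, MeOH) returns to the route at 10.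

The second is step 5, together with the cold isolation in step 3. The β-keto acid may decarboxylate, or traces of HCl may strip the enol silyl group during chloride formation and lead to oligomers. A fallback that keeps the same two ring bonds but uses a robust ketone mask sets out from methyl 3-oxohexanoate 4 and methyl acetoacetate 1. Ketalization of 4 with ethane-1,2-diol (TsOH, toluene, water separator) gives methyl 2-(2-propyl-1,3-dioxolan-2-yl)acetate F3. Claisen acylation of the dianion of 1 (NaH then n-BuLi, THF, 0 °C, two equivalents of dianion) by F3 should give methyl 3,5-dioxo-6-(2-propyl-1,3-dioxolan-2-yl)hexanoate F4. Dilute aqueous HCl in THF liberates methyl 3,5,7-trioxodecanoate F5. At about pH 9 (aqueous carbonate buffer, MeOH) F5 should undergo the C1'–C6' aldol closure and dehydrate on acidification, returning to the route at 10.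

The third is step 10. Methylation of the hydrogen-bonded hydroxyl may be sluggish, and the phenoxide may cause acyl migration or cleavage of the depside ester on prolonged heating. A fallback that differentiates the two hydroxyls before the rings are joined sets out from 10. Selective benzylation of the free 4-OH (BnBr 1.05 equiv, K2CO3, acetone, rt) gives methyl 4-(benzyloxy)-2-hydroxy-6-propylbenzoate F6. Methylation (MeI, K2CO3, DMF, 50 °C) gives methyl 4-(benzyloxy)-2-methoxy-6-propylbenzoate F7, and hydrogenolysis (H2, Pd/C, EtOAc) gives methyl 4-hydroxy-2-methoxy-6-propylbenzoate F8. Esterification of F8 with acid 12 under the conditions of step 9 (through 13) returns to the route at 15, bypassing steps 9 and 10.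

**Further compounds**
F1 | step 6 | trans-methyl 2,4-dioxo-6-propylcyclohexane-1-carboxylate (racemic, relative configuration shown) | CCC[C@@H]1CC(=O)CC(=O)[C@H]1C(=O)OC
F2 | step 6 | methyl 3,5-dibromo-2,4-dihydroxy-6-propylbenzoate | CCCc1c(Br)c(O)c(Br)c(O)c1C(=O)OC
F3 | step 5 | methyl 2-(2-propyl-1,3-dioxolan-2-yl)acetate | CCCC1(CC(=O)OC)OCCO1
F4 | step 5 | methyl 3,5-dioxo-6-(2-propyl-1,3-dioxolan-2-yl)hexanoate | CCCC1(CC(=O)CC(=O)CC(=O)OC)OCCO1
F5 | step 5 | methyl 3,5,7-trioxodecanoate | CCCC(=O)CC(=O)CC(=O)CC(=O)OC
F6 | step 10 | methyl 4-(benzyloxy)-2-hydroxy-6-propylbenzoate | CCCc1cc(OCc2ccccc2)cc(O)c1C(=O)OC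
F7 | step 10 | methyl 4-(benzyloxy)-2-methoxy-6-propylbenzoate | CCCc1cc(OCc2ccccc2)cc(OC)c1C(=O)OC
F8 | step 10 | methyl 4-hydroxy-2-methoxy-6-propylbenzoate | CCCc1cc(O)cc(OC)c1C(=O)OC
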